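## Retrosynthetic overview

1. The target is a tetrahydrofuran (O1, C2–C5) with guaiacyl on C2, CH2OH (C9) on C3 and veratrylmethyl (C7') on C4. C4 is set last, by hydrogenating an exocyclic C4=C7' benzylidene on the face away from a bulky C9 silyl ether; the same hydrogenation frees the phenol.
2. The only ring is cut at O1–C2 and C3–C4. The strategy rests on this feature: guaiacyl–C2–C3–C9 is a cinnamaldehyde unit, and O1–C5–C4–C7'–veratryl is a 3-arylpropargyl alcohol.
3. Both bonds, the ring and the C2/C3 stereocentres are made in one flask by iminium–enamine catalysis combined with alkyne activation by divalent palladium (oxa-Michael addition, then 5-exo-dig carbocyclisation). C9 is reduced in the same flask.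
4. The enal comes from O-benzylvanillin by Wittig formyl-olefination; the alkynol comes from 4-iodoveratrole and propargyl alcohol by Sonogashira coupling.

Key step: step 3

Assumption: with the numbering O1, C2 (guaiacyl), C3 (bearing C9), C4 (bearing C7'), C5, the target is (2S,3R,4R), 2,3-trans and 3,4-cis; the (S)-amine is chosen because the alcohol should enter the iminium ion anti to the catalyst's shielding group, which corresponds to (S) at C2.

## Route

Step 1
Reactants: 1 4-(benzyloxy)-3-methoxybenzaldehyde (O-benzylvanillin)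
Product: 2 (E)-3-[4-(benzyloxy)-3-methoxyphenyl]acrylaldehyde
Conditions: Ph3P=CHCHO (1.1 equiv), toluene, 80 °C
Reagents that add atoms: (triphenylphosphoranylidene)acetaldehyde, O=CC=P(c1ccccc1)(c1ccccc1)c1ccccc1
Why: Wittig olefination with the stabilised formylmethylene ylide should give the E-enal under thermodynamic control, and the near-stoichiometric ylide limits a second homologation.

Step 2
Reactants: 3 4-iodo-1,2-dimethoxybenzene; 4 prop-2-yn-1-ol
Product: 5 3-(3,4-dimethoxyphenyl)prop-2-yn-1-ol
Conditions: PdCl2(PPh3)2 (2 mol%), CuI (4 mol%), Et3N, THF, rt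
Reagents that add atoms: none
Why: Sonogashira coupling of an aryl iodide with a terminal alkyne is reliable at room temperature and tolerates the free hydroxyl group.

Step 3
Reactants: 2 (E)-3-[4-(benzyloxy)-3-methoxyphenyl]acrylaldehyde; 5 3-(3,4-dimethoxyphenyl)prop-2-yn-1-ol (2 equiv)
Product: 7 [(2S,3R,E)-2-[4-(benzyloxy)-3-methoxyphenyl]-4-(3,4-dimethoxybenzylidene)tetrahydrofuran-3-yl]methanol, via tetrahydrofuran-3-carbaldehyde 6 (not isolated)
Conditions: (S)-2-[diphenyl(trimethylsilyloxy)methyl]pyrrolidine (20 mol%), PdCl2 (5 mol%), PhCO2H (20 mol%), CHCl3, 4 °C; then MeOH, NaBH4, −20 °C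
Reagents that add atoms: none
Why: Proposed new method: the amine condenses with enal 2 to an E,s-trans iminium ion, alcohol 5 adds reversibly at C2 (oxa-Michael), the resulting enamine carbon C3 attacks C4 of the alkyne held as a π-complex of divalent palladium, and protodepalladation plus hydrolysis release aldehyde 6 and both catalysts before borohydride reduces C9, so that C3 can no longer epimerise and the alkene can no longer migrate through a dienamine. The closest known reaction type is the amine and divalent-palladium co-catalysed dynamic kinetic oxa-Michael/carbocyclisation of enals with terminal propargylic alcohols, extended here to an aryl-capped alkyne that should still bind palladium and accept the enamine, though more slowly. The tetrahydrofuran ring closes in the 5-exo-dig mode through the C3–C4 bond. C2 is set (S) because the alcohol enters the iminium ion anti to the diphenyl(silyloxy)methyl group of the (S)-catalyst and only this matched adduct cyclises quickly, which drains the reversible first step to one enantiomer; C3 is set trans to the C2 aryl group by the E-enamine closing with that aryl group pseudo-equatorial, which is also the thermodynamic arrangement. The step needs 5-exo rather than 6-endo closure and survival of the exocyclic alkene: the short O1–C5 tether favours attack at C4, anti carbopalladation places the veratryl group cis to C3 (E), and styrenic conjugation with the veratryl ring disfavours migration of the double bond into the ring.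

Step 4
Reactants: 7 [(2S,3R,E)-2-[4-(benzyloxy)-3-methoxyphenyl]-4-(3,4-dimethoxybenzylidene)tetrahydrofuran-3-yl]methanol
Product: 8 tert-butyl{[(2S,3R,E)-2-[4-(benzyloxy)-3-methoxyphenyl]-4-(3,4-dimethoxybenzylidene)tetrahydrofuran-3-yl]methoxy}diphenylsilane
Conditions: TBDPSCl, imidazole, DMF, rt
Reagents that add atoms: tert-butyl(chloro)diphenylsilane (TBDPSCl), CC(C)(C)[Si](Cl)(c1ccccc1)c1ccccc1
Why: Silylation of the unhindered primary alcohol is routine and installs a bulky, non-coordinating group on C9 that survives hydrogenation.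

Step 5
Reactants: 8 tert-butyl{[(2S,3R,E)-2-[4-(benzyloxy)-3-methoxyphenyl]-4-(3,4-dimethoxybenzylidene)tetrahydrofuran-3-yl]methoxy}diphenylsilane
Product: 9 4-[(2S,3R,4R)-3-{[(tert-butyldiphenylsilyl)oxy]methyl}-4-(3,4-dimethoxybenzyl)tetrahydrofuran-2-yl]-2-methoxyphenol
Conditions: H2 (1 atm), 10% Pd/C, EtOAc, rt
Reagents that add atoms: none
Why: Heterogeneous hydrogenation should deliver hydrogen to C4=C7' on the face anti to the adjacent CH2OTBDPS group (pushed pseudo-axial by A(1,3) strain with the cis veratryl group), setting C4 (R) with the benzyl group cis to C9; the aryl benzyl ether is hydrogenolysed in the same operation, and neutral conditions should spare the cyclic C2–O1 benzylic ether.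

Step 6
Reactants: 9 4-[(2S,3R,4R)-3-{[(tert-butyldiphenylsilyl)oxy]methyl}-4-(3,4-dimethoxybenzyl)tetrahydrofuran-2-yl]-2-methoxyphenol
Product: 10 4-[(2S,3R,4R)-4-(3,4-dimethoxybenzyl)-3-(hydroxymethyl)tetrahydrofuran-2-yl]-2-methoxyphenol (4'-O-methyllariciresinol)
Conditions: TBAF, AcOH, THF, 0 °C to rt
Reagents that add atoms: none
Why: Fluoride-mediated cleavage of the primary silyl ether is routine, and acetic acid buffering keeps the free phenol protonated; no stereocentre is touched.

## Compound list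

1 | 4-(benzyloxy)-3-methoxybenzaldehyde (O-benzylvanillin) | COc1cc(C=O)ccc1OCc1ccccc1 | starting material
2 | (E)-3-[4-(benzyloxy)-3-methoxyphenyl]acrylaldehyde | COc1cc(/C=C/C=O)ccc1OCc1ccccc1 | intermediate
3 | 4-iodo-1,2-dimethoxybenzene | COc1ccc(I)cc1OC | starting material
4 | prop-2-yn-1-ol (propargyl alcohol) | C#CCO | starting material
5 | 3-(3,4-dimethoxyphenyl)prop-2-yn-1-ol | COc1ccc(C#CCO)cc1OC | intermediate
6 | (2S,3S,E)-2-[4-(benzyloxy)-3-methoxyphenyl]-4-(3,4-dimethoxybenzylidene)tetrahydrofuran-3-carbaldehyde | COc1cc([C@H]2OC/C(=C/c3ccc(OC)c(OC)c3)[C@@H]2C=O)ccc1OCc1ccccc1 | intermediate (not isolated)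
7 | [(2S,3R,E)-2-[4-(benzyloxy)-3-methoxyphenyl]-4-(3,4-dimethoxybenzylidene)tetrahydrofuran-3-yl]methanol | COc1cc([C@H]2OC/C(=C/c3ccc(OC)c(OC)c3)[C@@H]2CO)ccc1OCc1ccccc1 | intermediate
8 | tert-butyl{[(2S,3R,E)-2-[4-(benzyloxy)-3-methoxyphenyl]-4-(3,4-dimethoxybenzylidene)tetrahydrofuran-3-yl]methoxy}diphenylsilane | COc1cc([C@H]2OC/C(=C/c3ccc(OC)c(OC)c3)[C@@H]2CO[Si](c2ccccc2)(c2ccccc2)C(C)(C)C)ccc1OCc1ccccc1 | intermediate
9 | 4-[(2S,3R,4R)-3-{[(tert-butyldiphenylsilyl)oxy]methyl}-4-(3,4-dimethoxybenzyl)tetrahydrofuran-2-yl]-2-methoxyphenol | COc1cc([C@H]2OC[C@H](Cc3ccc(OC)c(OC)c3)[C@@H]2CO[Si](c2ccccc2)(c2ccccc2)C(C)(C)C)ccc1O | intermediate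
10 | 4-[(2S,3R,4R)-4-(3,4-dimethoxybenzyl)-3-(hydroxymethyl)tetrahydrofuran-2-yl]-2-methoxyphenol (4'-O-methyllariciresinol) | COc1cc([C@H]2OC[C@H](Cc3ccc(OC)c(OC)c3)[C@@H]2CO)ccc1O | target

## Step count and risks

Total step count: 6. Longest linear sequence: 5 steps (steps 1, 3, 4, 5, 6 from compound 1).

Steps most likely to fail:

**1. Step 3.** Attack of the enamine on the internal, aryl-capped alkyne may be too slow, so that retro-oxa-Michael reaction and acetal formation consume the partners. Closure may also turn 6-endo, or the benzylidene double bond may migrate into conjugation with the aldehyde (erasing C3) before the reduction.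

Fallback (known chemistry), setting out from 1 and 5 and returning to the route at 7:
- Vinylmagnesium bromide (THF, 0 °C) adds to 1 to give racemic 1-[4-(benzyloxy)-3-methoxyphenyl]prop-2-en-1-ol F1.
- Lipase-catalysed acetylation (Candida antarctica lipase B, vinyl acetate) removes the (R)-enantiomer as its acetate and leaves (S)-1-[4-(benzyloxy)-3-methoxyphenyl]prop-2-en-1-ol F2, which carries the future C2.
- Alcohol 5 is converted by an Appel reaction (CBr4, PPh3, CH2Cl2) into 4-(3-bromoprop-1-yn-1-yl)-1,2-dimethoxybenzene F3.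
- F3 alkylates F2 (NaH, THF–DMF) to give (S)-1-(benzyloxy)-4-(1-{[3-(3,4-dimethoxyphenyl)prop-2-yn-1-yl]oxy}prop-2-en-1-yl)-2-methoxybenzene F4.
- Buffered epoxidation of the vinyl group (mCPBA, NaHCO3, CH2Cl2) gives 2-[(R)-[4-(benzyloxy)-3-methoxyphenyl]{[3-(3,4-dimethoxyphenyl)prop-2-yn-1-yl]oxy}methyl]oxirane F5 as both epimers at the oxirane carbon, which becomes a planar radical centre.
- Cp2TiCl (trivalent titanium, made from Cp2TiCl2 and Zn in THF) opens the oxirane homolytically to the C3 radical with C9 as a titanium alkoxide. The radical closes 5-exo-dig onto the aryl alkyne through a chair-like transition state with the C2 aryl group pseudo-equatorial, which should give the 2,3-trans ring.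
- Hydrogen-atom transfer to the linear α-aryl vinyl radical from the less hindered C5 side, followed by acidic work-up, should give 7. The alkene geometry is erased in step 5 in any case.

**2. Step 5.** Facial selectivity at C4 may be incomplete, the double bond may migrate into the ring on the catalyst surface, or the cyclic C2–O1 benzylic bond may be hydrogenolysed during the exposure needed for debenzylation.

Fallback, setting out from 8 and returning at 9. C4 is set by hydroboration instead of hydrogenation: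
- Ozonolysis of 8 (O3, CH2Cl2–MeOH, −78 °C; Me2S) cleaves the benzylidene to (4R,5S)-5-[4-(benzyloxy)-3-methoxyphenyl]-4-{[(tert-butyldiphenylsilyl)oxy]methyl}dihydrofuran-3(2H)-one F6.
- Wittig methylenation (Ph3P=CH2, THF, −78 to 0 °C) gives tert-butyl{[(2S,3R)-2-[4-(benzyloxy)-3-methoxyphenyl]-4-methylenetetrahydrofuran-3-yl]methoxy}diphenylsilane F7.
- 9-BBN (THF) should add to the 1,1-disubstituted alkene from the face anti to C9 to give 9-{[(3R,4R,5S)-5-[4-(benzyloxy)-3-methoxyphenyl]-4-{[(tert-butyldiphenylsilyl)oxy]methyl}tetrahydrofuran-3-yl]methyl}-9-borabicyclo[3.3.1]nonane F8.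
- F8 is cross-coupled without isolation with 3 in a B-alkyl Suzuki–Miyaura reaction (PdCl2(dppf), aqueous K3PO4, THF–DMF, 50 °C) to give tert-butyl{[(2S,3R,4R)-2-[4-(benzyloxy)-3-methoxyphenyl]-4-(3,4-dimethoxybenzyl)tetrahydrofuran-3-yl]methoxy}diphenylsilane F9.
- A brief hydrogenolysis of the aryl benzyl ether alone (H2, Pd/C, EtOAc) then gives 9.

**3. Step 1.** The product enal is itself an aldehyde and may react a second time with the ylide (over-homologation to the dienal), while the electron-rich starting aldehyde reacts slowly.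

Fallback, setting out from 1 and returning at 2:
- Horner–Wadsworth–Emmons olefination (triethyl phosphonoacetate, NaH, THF) gives ethyl (E)-3-[4-(benzyloxy)-3-methoxyphenyl]acrylate F10.
- DIBAL-H (CH2Cl2, −78 °C) reduces it to (E)-3-[4-(benzyloxy)-3-methoxyphenyl]prop-2-en-1-ol F11.
- MnO2 (CH2Cl2, rt) oxidises the allylic alcohol to 2.

## Further compounds

F1 | step 3 | racemic 1-[4-(benzyloxy)-3-methoxyphenyl]prop-2-en-1-ol | C=CC(O)c1ccc(OCc2ccccc2)c(OC)c1
F2 | step 3 | (S)-1-[4-(benzyloxy)-3-methoxyphenyl]prop-2-en-1-ol | C=C[C@H](O)c1ccc(OCc2ccccc2)c(OC)c1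
F3 | step 3 | 4-(3-bromoprop-1-yn-1-yl)-1,2-dimethoxybenzene | COc1ccc(C#CCBr)cc1OC
F4 | step 3 | (S)-1-(benzyloxy)-4-(1-{[3-(3,4-dimethoxyphenyl)prop-2-yn-1-yl]oxy}prop-2-en-1-yl)-2-methoxybenzene | C=C[C@H](OCC#Cc1ccc(OC)c(OC)c1)c1ccc(OCc2ccccc2)c(OC)c1
F5 | step 3 | 2-[(R)-[4-(benzyloxy)-3-methoxyphenyl]{[3-(3,4-dimethoxyphenyl)prop-2-yn-1-yl]oxy}methyl]oxirane (both oxirane epimers) | C1OC1[C@H](OCC#Cc1ccc(OC)c(OC)c1)c1ccc(OCc2ccccc2)c(OC)c1
F6 | step 5 | (4R,5S)-5-[4-(benzyloxy)-3-methoxyphenyl]-4-{[(tert-butyldiphenylsilyl)oxy]methyl}dihydrofuran-3(2H)-one | COc1cc([C@H]2OCC(=O)[C@@H]2CO[Si](c2ccccc2)(c2ccccc2)C(C)(C)C)ccc1OCc1ccccc1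
F7 | step 5 | tert-butyl{[(2S,3R)-2-[4-(benzyloxy)-3-methoxyphenyl]-4-methylenetetrahydrofuran-3-yl]methoxy}diphenylsilane | COc1cc([C@H]2OCC(=C)[C@@H]2CO[Si](c2ccccc2)(c2ccccc2)C(C)(C)C)ccc1OCc1ccccc1
F8 | step 5 | 9-{[(3R,4R,5S)-5-[4-(benzyloxy)-3-methoxyphenyl]-4-{[(tert-butyldiphenylsilyl)oxy]methyl}tetrahydrofuran-3-yl]methyl}-9-borabicyclo[3.3.1]nonane | COc1cc([C@H]2OC[C@H](CB3C4CCCC3CCC4)[C@@H]2CO[Si](c2ccccc2)(c2ccccc2)C(C)(C)C)ccc1OCc1ccccc1
F9 | step 5 | tert-butyl{[(2S,3R,4R)-2-[4-(benzyloxy)-3-methoxyphenyl]-4-(3,4-dimethoxybenzyl)tetrahydrofuran-3-yl]methoxy}diphenylsilane | COc1cc([C@H]2OC[C@H](Cc3ccc(OC)c(OC)c3)[C@@H]2CO[Si](c2ccccc2)(c2ccccc2)C(C)(C)C)ccc1OCc1ccccc1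
F10 | step 1 | ethyl (E)-3-[4-(benzyloxy)-3-methoxyphenyl]acrylate | CCOC(=O)/C=C/c1ccc(OCc2ccccc2)c(OC)c1
F11 | step 1 | (E)-3-[4-(benzyloxy)-3-methoxyphenyl]prop-2-en-1-ol | OC/C=C/c1ccc(OCc2ccccc2)c(OC)c1
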